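**Plan**

1. Cuts: the exocyclic C5=CH bond (Knoevenagel) divides the target into left dione 46 and right enal 25; then the two aryl ester C–O bonds; then, in each half, C5–C6 of the carbocycle (vinylogous aldol), the pyran O2–C3 bond, the C8–C8a bond (vinyllithium + Weinreb amide) and the C3–alkyne bond (Sonogashira).
2. Enabling feature (right bicycle, primed isochromene numbers): C5' is the γ-carbon of the chain O2'–C3'=C4'–C4a'=C8a'–C8'=O, and C6' carries oxygen next to the tertiary C7' carbinol. A 4a'-methyl pyranyl ketone with a C6' aldehyde therefore closes ring B' (C4a'–C5'–C6'–C7'–C8'–C8a') by an intramolecular vinylogous aldol.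
3. Forward: dibromide 4 gives two bromo-enynols that differ only in the side-chain silyl group. The tert-butyldimethylsilyl ether (6) stays on through the aldol of the right half and is turned into the enal just before the union; the triethylsilyl ether (28) falls off in the acidic work-up of the left half, where the alcohol is acetylated. Each bromide is acylated by its Weinreb amide; the pyran ring closes next, then the carbocycle; the halves are esterified, joined last, and the phenols freed at the end.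
4. Stereochemistry: C7' (R) is bought as (S)-2-methylglycidol and relayed to C6' (R) through a magnesium chelate in step 12. The left C7 (S) has the mirror-image arrangement and comes from (R)-2-methylglycidol.
5. Alkene geometry: E side chains from (E)-pent-2-en-4-yn-1-ol; the tetrasubstituted alkene from anti bromination; the (5Z) ylidene by thermodynamic control.

Key step: step 12

Assumption: the monocyclic 3-acyl-4-methyl-2H-pyrans (16, 17, 38, 39, 41, 42, 43) are written, and expected to react, as closed push–pull 2H-pyrans; a small, rapidly equilibrating share of the ring-opened 1-oxatriene would be drawn back through the pyran in steps 12 and 30, after which the bicycle cannot open.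

**Right-half bromo-enynol 6**

Step 1
Reactants: 1 (2E)-pent-2-en-4-yn-1-ol
Product: 2 tert-butyldimethyl{[(2E)-pent-2-en-4-yn-1-yl]oxy}silane
Conditions: t-BuMe2SiCl (1.1 equiv), imidazole (1.5 equiv), CH2Cl2, 0 → 20 °C
Reagents that add atoms: tert-butylchlorodimethylsilane, CC(C)(C)[Si](C)(C)Cl
Why: Silylation of a primary alcohol with a silyl chloride and imidazole is routine, and the tert-butyldimethylsilyl ether should last through the coupling, the hydride reduction, the organolithium step, the DDQ treatment and the magnesium-mediated aldol addition of the right half.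

Step 2
Reactants: 3 ethyl but-2-ynoate
Product: 4 ethyl (2E)-2,3-dibromobut-2-enoate
Conditions: Br2 (1.05 equiv), LiBr (2 equiv), AcOH, 20 °C, dark
Reagents that add atoms: bromine, BrBr
Why: Bromide-assisted electrophilic bromination of the electron-poor alkyne is an anti addition, so the two bromines should end up trans and the ester cis to the C3 bromine that the enyne will replace.

Step 3
Reactants: 4 ethyl (2E)-2,3-dibromobut-2-enoate; 2 tert-butyldimethyl{[(2E)-pent-2-en-4-yn-1-yl]oxy}silane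
Product: 5 ethyl (2E,6E)-2-bromo-8-[(tert-butyldimethylsilyl)oxy]-3-methylocta-2,6-dien-4-ynoate
Conditions: PdCl2(PPh3)2 (3 mol %), CuI (5 mol %), i-Pr2NH (3 equiv), THF, 20 °C
Reagents that add atoms: none
Why: Sonogashira coupling should occur with retention at the more electrophilic β-carbon–bromine bond of the α,β-dibromo enoate (a vinylogous acyl bromide), which keeps the α-bromide for later metalation and places the ester cis to the new alkynyl group.

Step 4
Reactants: 5 ethyl (2E,6E)-2-bromo-8-[(tert-butyldimethylsilyl)oxy]-3-methylocta-2,6-dien-4-ynoate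
Product: 6 (2E,6E)-2-bromo-8-[(tert-butyldimethylsilyl)oxy]-3-methylocta-2,6-dien-4-yn-1-ol
Conditions: i-Bu2AlH (2.3 equiv), CH2Cl2, −78 °C; aq. potassium sodium tartrate
Reagents that add atoms: none
Why: 1,2-Reduction of the enoate by i-Bu2AlH at low temperature should give the allylic alcohol without touching the vinyl bromide, the enyne or the silyl ether.

**(R)-Weinreb amide 10 (right half)**

Step 5
Reactants: 7 (S)-2-methylglycidol
Product: 8 (2S)-3-[(4-methoxyphenyl)methoxy]-2-methylpropane-1,2-diol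
Conditions: 4-MeOC6H4CH2OH (4 equiv), NaH (0.2 equiv), 70 °C
Reagents that add atoms: 4-methoxybenzyl alcohol, COc1ccc(CO)cc1
Why: Base-catalysed SN2 opening of the 2,2-disubstituted epoxide by the benzylic alkoxide occurs at the unsubstituted carbon, so the quaternary stereocentre is untouched (a Payne shift of this substrate is degenerate and returns the same enantiomer).

Step 6
Reactants: 8 (2S)-3-[(4-methoxyphenyl)methoxy]-2-methylpropane-1,2-diol
Product: 9 (2R)-2-hydroxy-3-[(4-methoxyphenyl)methoxy]-2-methylpropanoic acid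
Conditions: TEMPO (0.2 equiv), PhI(OAc)2 (2.4 equiv), MeCN/H2O (1:1), 20 °C
Reagents that add atoms: water, O
Why: TEMPO/PhI(OAc)2 oxidation in aqueous acetonitrile should take the primary alcohol through the aldehyde hydrate to the acid while the tertiary alcohol and the benzyl-type ether stay inert.

Step 7
Reactants: 9 (2R)-2-hydroxy-3-[(4-methoxyphenyl)methoxy]-2-methylpropanoic acid
Product: 10 (2R)-2-hydroxy-N-methoxy-3-[(4-methoxyphenyl)methoxy]-N,2-dimethylpropanamide
Conditions: MeNH(OMe)·HCl (1.5 equiv), EDC·HCl (1.5 equiv), HOBt (1.5 equiv), N-methylmorpholine (3 equiv), CH2Cl2, 0 → 20 °C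
Reagents that add atoms: N,O-dimethylhydroxylamine hydrochloride, CNOC.Cl
Why: Carbodiimide/HOBt amide coupling of the α-hydroxy acid should give the Weinreb amide, the hindered tertiary hydroxyl being too poor a nucleophile to compete.

**Right half: enal 25**

Step 8
Reactants: 6 (2E,6E)-2-bromo-8-[(tert-butyldimethylsilyl)oxy]-3-methylocta-2,6-dien-4-yn-1-ol; 10 (2R)-2-hydroxy-N-methoxy-3-[(4-methoxyphenyl)methoxy]-N,2-dimethylpropanamide
Product: 13 (2R,4E,8E)-10-[(tert-butyldimethylsilyl)oxy]-2-hydroxy-4-(hydroxymethyl)-1-[(4-methoxyphenyl)methoxy]-2,5-dimethyldeca-4,8-dien-6-yn-3-one, via dilithio vinyl species 11 (not isolated), via chloromagnesium alkoxide 12 (not isolated)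
Conditions: 6 (1.2 equiv), t-BuLi (3.1 equiv per 6), Et2O, −78 °C; add 10 pre-treated with i-PrMgCl (1.0 equiv, THF, −78 °C); −78 → −20 °C; aq. NH4Cl
Reagents that add atoms: none
Why: Bromine–lithium exchange on the lithium alkoxide of 6 proceeds with retention of alkene geometry and the vinyllithium adds once to the Weinreb amide (chelated tetrahedral intermediate, tertiary hydroxyl masked as its magnesium alkoxide), and the near-neutral NH4Cl work-up then releases the ketone while leaving the silyl ether in place (Weinreb ketone synthesis).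

Step 9
Reactants: 13 (2R,4E,8E)-10-[(tert-butyldimethylsilyl)oxy]-2-hydroxy-4-(hydroxymethyl)-1-[(4-methoxyphenyl)methoxy]-2,5-dimethyldeca-4,8-dien-6-yn-3-one
Product: 14 (2R,4E,8E)-10-[(tert-butyldimethylsilyl)oxy]-1,2-dihydroxy-4-(hydroxymethyl)-2,5-dimethyldeca-4,8-dien-6-yn-3-one
Conditions: DDQ (1.3 equiv), CH2Cl2/pH 7 buffer (NaH2PO4/Na2HPO4) 10:1, 0 °C
Reagents that add atoms: none
Why: Oxidative cleavage of the 4-methoxybenzyl ether by DDQ in wet solvent (water intercepts the oxocarbenium ion before the neighbouring tertiary hydroxyl can) is placed before the pyran exists, when the benzyl-type ether is the only group electron-rich enough to give up a hydride and the silyl ether is not affected.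

Step 10
Reactants: 14 (2R,4E,8E)-10-[(tert-butyldimethylsilyl)oxy]-1,2-dihydroxy-4-(hydroxymethyl)-2,5-dimethyldeca-4,8-dien-6-yn-3-one
Product: 16 (2R)-1-{6-[(1E)-3-[(tert-butyldimethylsilyl)oxy]prop-1-en-1-yl]-4-methyl-2H-pyran-3-yl}-2,3-dihydroxy-2-methylpropan-1-one, via dienaminone 15 (not isolated)
Conditions: pyrrolidine (1.5 equiv), MeOH, 0 → 20 °C; then AcOH (3 equiv), 40 °C
Reagents that add atoms: none
Why: Pyrrolidine should add in a 1,6 (aza-Michael) sense to the alkyne terminus of the acceptor-substituted enyne, and acid then exchanges nitrogen for the tethered hydroxyl at that same carbon (the addition–elimination by which enaminones are closed to chromones and pyranones), so the ring can only close six-membered and the furan-forming 5-exo-dig mode typical of direct cyclisation of (Z)-enynols has no pathway.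

Step 11
Reactants: 16 (2R)-1-{6-[(1E)-3-[(tert-butyldimethylsilyl)oxy]prop-1-en-1-yl]-4-methyl-2H-pyran-3-yl}-2,3-dihydroxy-2-methylpropan-1-one
Product: 17 (2R)-3-{6-[(1E)-3-[(tert-butyldimethylsilyl)oxy]prop-1-en-1-yl]-4-methyl-2H-pyran-3-yl}-2-hydroxy-2-methyl-3-oxopropanal
Conditions: SO3·pyridine (3 equiv), DMSO, i-Pr2NEt (5 equiv), CH2Cl2, 0 °C; used crude
Reagents that add atoms: none
Why: Parikh–Doering oxidation should convert the only primary alcohol into the aldehyde under cold, buffered conditions that spare the tertiary alcohol, the vicinal C–C bond, the silyl ether and the dienol ether, and the aldehyde formed cannot enolise.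

Step 12
Reactants: 17 (2R)-3-{6-[(1E)-3-[(tert-butyldimethylsilyl)oxy]prop-1-en-1-yl]-4-methyl-2H-pyran-3-yl}-2-hydroxy-2-methyl-3-oxopropanal
Product: 19 (6R,7R)-3-[(1E)-3-[(tert-butyldimethylsilyl)oxy]prop-1-en-1-yl]-6,7-dihydroxy-7-methyl-5,6,7,8-tetrahydro-1H-isochromen-8-one, via magnesium dienolate 18 (not isolated)
Conditions: MgBr2·OEt2 (3 equiv), i-Pr2NEt (4 equiv), CH2Cl2 (0.01 M), −20 → 0 °C; aq. NH4Cl
Reagents that add atoms: none
Why: MgBr2 binds the C7' oxygen (as its magnesium alkoxide) together with the C8' ketone and the C6' aldehyde, which acidifies the vinylogous C4a' methyl enough for i-Pr2NEt to take a proton and give the extended magnesium dienolate 18; the closest known reactions are magnesium-halide/amine direct aldol additions, intramolecular vinylogous aldol additions and chelation-controlled additions to α-hydroxy aldehydes. Only the γ-carbon can reach the aldehyde, and it should do so in a 6-(enolendo)-exo-trig closure that forms C5'–C6' and ring B', since attack through the α-carbon would give a four-membered ring. The new C6' centre is controlled by the bought C7' centre through the five-membered magnesium chelate: the aldehyde oxygen is held syn to the C7' oxygen, the tether delivers C5' to the face on the C8' side, and the C6' oxygen should therefore end cis to the C7' oxygen (6'R). The same cis-diol, with the methyl equatorial and the two oxygens bridged by magnesium, should also be favoured at equilibrium, so retro-aldol exchange would not erode it. Chemoselectivity rests on the substrate: the α-hydroxy aldehyde has no α-proton, the methyl is the only acidic carbon, the side-chain oxygen stays silylated so that no second carbonyl group is on offer, and dilution keeps two molecules apart.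

Step 13
Reactants: 20 orsellinic acid (2,4-dihydroxy-6-methylbenzoic acid)
Product: 21 tert-butyldimethylsilyl 2,4-bis[(tert-butyldimethylsilyl)oxy]-6-methylbenzoate
Conditions: t-BuMe2SiCl (3.5 equiv), imidazole (7 equiv), DMF, 40 °C
Reagents that add atoms: tert-butylchlorodimethylsilane, CC(C)(C)[Si](C)(C)Cl
Why: Exhaustive silylation with a silyl chloride and imidazole should give the bis-silyl ether silyl ester, the form needed for a neutral acid-chloride synthesis.

Step 14
Reactants: 21 tert-butyldimethylsilyl 2,4-bis[(tert-butyldimethylsilyl)oxy]-6-methylbenzoate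
Product: 22 2,4-bis[(tert-butyldimethylsilyl)oxy]-6-methylbenzoyl chloride
Conditions: (COCl)2 (1.2 equiv), DMF (cat.), CH2Cl2, 0 → 20 °C
Reagents that add atoms: oxalyl chloride, O=C(Cl)C(Cl)=O
Why: Oxalyl chloride with catalytic DMF converts a silyl ester directly into the acid chloride under neutral conditions (Wissner–Grudzinskas method), so the aryl silyl ethers never meet HCl.

Step 15
Reactants: 19 (6R,7R)-3-[(1E)-3-[(tert-butyldimethylsilyl)oxy]prop-1-en-1-yl]-6,7-dihydroxy-7-methyl-5,6,7,8-tetrahydro-1H-isochromen-8-one; 22 2,4-bis[(tert-butyldimethylsilyl)oxy]-6-methylbenzoyl chloride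
Product: 23 (6R,7R)-3-[(1E)-3-[(tert-butyldimethylsilyl)oxy]prop-1-en-1-yl]-7-hydroxy-7-methyl-8-oxo-5,6,7,8-tetrahydro-1H-isochromen-6-yl 2,4-bis[(tert-butyldimethylsilyl)oxy]-6-methylbenzoate
Conditions: 22 (1.5 equiv), Et3N (3 equiv), DMAP (1 equiv), CH2Cl2, 0 → 20 °C
Reagents that add atoms: none
Why: DMAP-catalysed acylation should pick the secondary C6' hydroxyl over the tertiary, ketone-flanked C7' hydroxyl on steric grounds, and the mild amine base avoids retro-aldol cleavage and β-elimination of the new ester.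

Step 16
Reactants: 23 (6R,7R)-3-[(1E)-3-[(tert-butyldimethylsilyl)oxy]prop-1-en-1-yl]-7-hydroxy-7-methyl-8-oxo-5,6,7,8-tetrahydro-1H-isochromen-6-yl 2,4-bis[(tert-butyldimethylsilyl)oxy]-6-methylbenzoate
Product: 24 (6R,7R)-7-hydroxy-3-[(1E)-3-hydroxyprop-1-en-1-yl]-7-methyl-8-oxo-5,6,7,8-tetrahydro-1H-isochromen-6-yl 2,4-bis[(tert-butyldimethylsilyl)oxy]-6-methylbenzoate
Conditions: HF·pyridine (5 equiv), pyridine, THF, 0 °C
Reagents that add atoms: none
Why: Under acidic fluoride conditions a primary alkyl silyl ether is cleaved well before aryl silyl ethers, whose oxygen is less basic, so pyridine-buffered HF·pyridine should free only the allylic alcohol and leave the two phenol ethers, the aryl ester and the β-acyloxy ketone untouched (selective desilylation).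

Step 17
Reactants: 24 (6R,7R)-7-hydroxy-3-[(1E)-3-hydroxyprop-1-en-1-yl]-7-methyl-8-oxo-5,6,7,8-tetrahydro-1H-isochromen-6-yl 2,4-bis[(tert-butyldimethylsilyl)oxy]-6-methylbenzoate
Product: 25 (6R,7R)-7-hydroxy-7-methyl-8-oxo-3-[(1E)-3-oxoprop-1-en-1-yl]-5,6,7,8-tetrahydro-1H-isochromen-6-yl 2,4-bis[(tert-butyldimethylsilyl)oxy]-6-methylbenzoate
Conditions: activated MnO2 (15 equiv), CH2Cl2, 20 °C
Reagents that add atoms: none
Why: MnO2 oxidises allylic alcohols selectively, so the dienylic primary alcohol should give the (E)-enal while the tertiary α-ketol and the esters are left alone, and the enal is made only now so that it meets no base before the union.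

**Left-half bromo-enynol 28**

Step 18
Reactants: 1 (2E)-pent-2-en-4-yn-1-ol
Product: 26 triethyl{[(2E)-pent-2-en-4-yn-1-yl]oxy}silane
Conditions: Et3SiCl (1.1 equiv), imidazole (1.5 equiv), CH2Cl2, 0 °C
Reagents that add atoms: chlorotriethylsilane, CC[Si](Cl)(CC)CC
Why: Silylation with a silyl chloride and imidazole is routine, and the triethylsilyl ether should survive the coupling, the hydride reduction and the organolithium step yet fall to dilute acetic acid in the work-up of step 24, which frees the alcohol for acetylation.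

Step 19
Reactants: 4 ethyl (2E)-2,3-dibromobut-2-enoate; 26 triethyl{[(2E)-pent-2-en-4-yn-1-yl]oxy}silane
Product: 27 ethyl (2E,6E)-2-bromo-3-methyl-8-[(triethylsilyl)oxy]octa-2,6-dien-4-ynoate
Conditions: PdCl2(PPh3)2 (3 mol %), CuI (5 mol %), i-Pr2NH (3 equiv), THF, 20 °C
Reagents that add atoms: none
Why: The site-selective Sonogashira coupling of step 3 should apply unchanged to the triethylsilyl-protected enyne.

Step 20
Reactants: 27 ethyl (2E,6E)-2-bromo-3-methyl-8-[(triethylsilyl)oxy]octa-2,6-dien-4-ynoate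
Product: 28 (2E,6E)-2-bromo-3-methyl-8-[(triethylsilyl)oxy]octa-2,6-dien-4-yn-1-ol
Conditions: i-Bu2AlH (2.3 equiv), CH2Cl2, −78 °C; aq. potassium sodium tartrate
Reagents that add atoms: none
Why: The low-temperature 1,2-reduction of step 4 should give the allylic alcohol here too, the triethylsilyl ether being stable to the hydride and to the neutral tartrate work-up.

**(S)-Weinreb amide 32 (left half)**

Step 21
Reactants: 29 (R)-2-methylglycidol
Product: 30 (2R)-3-[(4-methoxyphenyl)methoxy]-2-methylpropane-1,2-diol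
Conditions: 4-MeOC6H4CH2OH (4 equiv), NaH (0.2 equiv), 70 °C
Reagents that add atoms: 4-methoxybenzyl alcohol, COc1ccc(CO)cc1
Why: The same SN2 epoxide opening at the unsubstituted carbon as in step 5, run on the enantiomeric glycidol, leaves the quaternary centre untouched.

Step 22
Reactants: 30 (2R)-3-[(4-methoxyphenyl)methoxy]-2-methylpropane-1,2-diol
Product: 31 (2S)-2-hydroxy-3-[(4-methoxyphenyl)methoxy]-2-methylpropanoic acid
Conditions: TEMPO (0.2 equiv), PhI(OAc)2 (2.4 equiv), MeCN/H2O (1:1), 20 °C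
Reagents that add atoms: water, O
Why: The TEMPO/PhI(OAc)2 oxidation of step 6 applies unchanged in the mirror-image series.

Step 23
Reactants: 31 (2S)-2-hydroxy-3-[(4-methoxyphenyl)methoxy]-2-methylpropanoic acid
Product: 32 (2S)-2-hydroxy-N-methoxy-3-[(4-methoxyphenyl)methoxy]-N,2-dimethylpropanamide
Conditions: MeNH(OMe)·HCl (1.5 equiv), EDC·HCl (1.5 equiv), HOBt (1.5 equiv), N-methylmorpholine (3 equiv), CH2Cl2, 0 → 20 °C
Reagents that add atoms: N,O-dimethylhydroxylamine hydrochloride, CNOC.Cl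
Why: The carbodiimide amide coupling of step 7 applies unchanged in the mirror-image series.

**Left half: dione 46**

Step 24
Reactants: 28 (2E,6E)-2-bromo-3-methyl-8-[(triethylsilyl)oxy]octa-2,6-dien-4-yn-1-ol; 32 (2S)-2-hydroxy-N-methoxy-3-[(4-methoxyphenyl)methoxy]-N,2-dimethylpropanamide
Product: 36 (2S,4E,8E)-2,10-dihydroxy-4-(hydroxymethyl)-1-[(4-methoxyphenyl)methoxy]-2,5-dimethyldeca-4,8-dien-6-yn-3-one, via dilithio vinyl species 33 (not isolated), via chloromagnesium alkoxide 34 (not isolated), via triethylsilyl ether 35 (not isolated)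
Conditions: 28 (1.2 equiv), t-BuLi (3.1 equiv per 28), Et2O, −78 °C; add 32 pre-treated with i-PrMgCl (1.0 equiv, THF, −78 °C); −78 → −20 °C; then AcOH/THF/H2O (3:1:1), 20 °C
Reagents that add atoms: none
Why: The halogen–lithium exchange and Weinreb ketone synthesis of step 8 should run in the same way with the triethylsilyl bromide and the enantiomeric amide, and the aqueous acetic acid work-up should release the ketone and cleave the primary triethylsilyl ether in one operation.

Step 25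
Reactants: 36 (2S,4E,8E)-2,10-dihydroxy-4-(hydroxymethyl)-1-[(4-methoxyphenyl)methoxy]-2,5-dimethyldeca-4,8-dien-6-yn-3-one
Product: 38 (2S)-2-hydroxy-1-{6-[(1E)-3-hydroxyprop-1-en-1-yl]-4-methyl-2H-pyran-3-yl}-3-[(4-methoxyphenyl)methoxy]-2-methylpropan-1-one, via dienaminone 37 (not isolated)
Conditions: pyrrolidine (1.5 equiv), MeOH, 0 → 20 °C; then AcOH (3 equiv), 40 °C
Reagents that add atoms: none
Why: The aza-Michael addition and nitrogen-for-oxygen exchange of step 10 should close the pyran here as well, the benzyl-type ether being inert to amine and acetic acid.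

Step 26
Reactants: 38 (2S)-2-hydroxy-1-{6-[(1E)-3-hydroxyprop-1-en-1-yl]-4-methyl-2H-pyran-3-yl}-3-[(4-methoxyphenyl)methoxy]-2-methylpropan-1-one
Product: 39 (2E)-3-{5-[(2S)-2-hydroxy-3-[(4-methoxyphenyl)methoxy]-2-methylpropanoyl]-4-methyl-6H-pyran-2-yl}prop-2-en-1-yl acetate
Conditions: Ac2O (1.2 equiv), pyridine, CH2Cl2, 0 °C
Reagents that add atoms: acetic anhydride, CC(=O)OC(C)=O
Why: Acetylation with acetic anhydride in pyridine without DMAP should take only the primary allylic alcohol, the tertiary α-ketol hydroxyl being unreactive.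

Step 27
Reactants: 39 (2E)-3-{5-[(2S)-2-hydroxy-3-[(4-methoxyphenyl)methoxy]-2-methylpropanoyl]-4-methyl-6H-pyran-2-yl}prop-2-en-1-yl acetate; 22 2,4-bis[(tert-butyldimethylsilyl)oxy]-6-methylbenzoyl chloride
Product: 41 (2S)-1-{6-[(1E)-3-(acetyloxy)prop-1-en-1-yl]-4-methyl-2H-pyran-3-yl}-3-[(4-methoxyphenyl)methoxy]-2-methyl-1-oxopropan-2-yl 2,4-bis[(tert-butyldimethylsilyl)oxy]-6-methylbenzoate, via lithium alkoxide 40 (not isolated)
Conditions: LiN(SiMe3)2 (1.05 equiv), THF, −78 °C; 22 (1.3 equiv), −78 → 0 °C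
Reagents that add atoms: none
Why: Deprotonation of the only hydroxyl and acylation of the tertiary lithium alkoxide by the 2,6-disubstituted aroyl chloride is the usual route to hindered mesitoate-type tert-alkyl esters, and one equivalent of base should leave the acetate and the vinylogous methyl alone.

Step 28
Reactants: 41 (2S)-1-{6-[(1E)-3-(acetyloxy)prop-1-en-1-yl]-4-methyl-2H-pyran-3-yl}-3-[(4-methoxyphenyl)methoxy]-2-methyl-1-oxopropan-2-yl 2,4-bis[(tert-butyldimethylsilyl)oxy]-6-methylbenzoate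
Product: 42 (2S)-1-{6-[(1E)-3-(acetyloxy)prop-1-en-1-yl]-4-methyl-2H-pyran-3-yl}-3-hydroxy-2-methyl-1-oxopropan-2-yl 2,4-bis[(tert-butyldimethylsilyl)oxy]-6-methylbenzoate
Conditions: DDQ (1.3 equiv), CH2Cl2/pH 7 buffer (NaH2PO4/Na2HPO4) 10:1, 0 °C, short contact
Reagents that add atoms: none
Why: DDQ oxidation should remove the 4-methoxybenzyl ether because the substrate has no free neighbouring hydroxyl to form an acetal and the 3-acyl-2H-pyran, a push–pull diene, should resist hydride abstraction during a brief buffered treatment in the cold.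

Step 29
Reactants: 42 (2S)-1-{6-[(1E)-3-(acetyloxy)prop-1-en-1-yl]-4-methyl-2H-pyran-3-yl}-3-hydroxy-2-methyl-1-oxopropan-2-yl 2,4-bis[(tert-butyldimethylsilyl)oxy]-6-methylbenzoate
Product: 43 (2S)-1-{6-[(1E)-3-(acetyloxy)prop-1-en-1-yl]-4-methyl-2H-pyran-3-yl}-2-methyl-1,3-dioxopropan-2-yl 2,4-bis[(tert-butyldimethylsilyl)oxy]-6-methylbenzoate
Conditions: Dess–Martin periodinane (1.5 equiv), NaHCO3, CH2Cl2, 0 → 20 °C
Reagents that add atoms: none
Why: Dess–Martin oxidation of the neopentyl-type primary alcohol should give the non-enolisable α-acyloxy aldehyde, and doing it at once forestalls acyl migration from the tertiary to the primary oxygen.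

Step 30
Reactants: 43 (2S)-1-{6-[(1E)-3-(acetyloxy)prop-1-en-1-yl]-4-methyl-2H-pyran-3-yl}-2-methyl-1,3-dioxopropan-2-yl 2,4-bis[(tert-butyldimethylsilyl)oxy]-6-methylbenzoate
Product: 45 (7S)-3-[(1E)-3-(acetyloxy)prop-1-en-1-yl]-6-hydroxy-7-methyl-8-oxo-5,6,7,8-tetrahydro-1H-isochromen-7-yl 2,4-bis[(tert-butyldimethylsilyl)oxy]-6-methylbenzoate (both C6 epimers), via magnesium dienolate 44 (not isolated)
Conditions: MgBr2·OEt2 (2 equiv), i-Pr2NEt (3 equiv), CH2Cl2 (0.005 M), −20 → 0 °C; aq. NH4Cl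
Reagents that add atoms: none
Why: The same magnesium-mediated vinylogous aldol addition should close the carbocycle 6-exo-trig (magnesium now bridging aldehyde and ketone); the new carbinol centre may form as a mixture, which does not matter because it is oxidised next, and the hindered aroyl group should not migrate.

Step 31
Reactants: 45 (7S)-3-[(1E)-3-(acetyloxy)prop-1-en-1-yl]-6-hydroxy-7-methyl-8-oxo-5,6,7,8-tetrahydro-1H-isochromen-7-yl 2,4-bis[(tert-butyldimethylsilyl)oxy]-6-methylbenzoate (both C6 epimers)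
Product: 46 (7S)-3-[(1E)-3-(acetyloxy)prop-1-en-1-yl]-7-methyl-6,8-dioxo-5,6,7,8-tetrahydro-1H-isochromen-7-yl 2,4-bis[(tert-butyldimethylsilyl)oxy]-6-methylbenzoate
Conditions: IBX (1.5 equiv), DMSO/THF (1:1), 20 °C
Reagents that add atoms: none
Why: IBX oxidation of a β-hydroxy ketone should give the 1,3-diketone without over-oxidising the new active methylene, which removes the C6 centre and leaves C7 (S) as set by the glycidol.

**Union and deprotection**

Step 32
Reactants: 46 (7S)-3-[(1E)-3-(acetyloxy)prop-1-en-1-yl]-7-methyl-6,8-dioxo-5,6,7,8-tetrahydro-1H-isochromen-7-yl 2,4-bis[(tert-butyldimethylsilyl)oxy]-6-methylbenzoate; 25 (6R,7R)-7-hydroxy-7-methyl-8-oxo-3-[(1E)-3-oxoprop-1-en-1-yl]-5,6,7,8-tetrahydro-1H-isochromen-6-yl 2,4-bis[(tert-butyldimethylsilyl)oxy]-6-methylbenzoate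
Product: 47 tetrakis(tert-butyldimethylsilyl) ether of CNP0283591.2 (all four phenols silylated; 5Z,7S,6'R,7'R)
Conditions: 46 (1.0 equiv), 25 (1.0 equiv), ethylenediammonium diacetate (10 mol %), 4 Å molecular sieves, CH2Cl2, 20 °C
Reagents that add atoms: none
Why: Knoevenagel condensation of the doubly activated C5 methylene (α to C6=O, vinylogous to C8=O) with the enal should give the dienylidene dione, the (5Z) geometry with the chain turned toward C6=O being the thermodynamic one and the enal E geometry being kept, while the weakly basic buffered catalyst spares the β-acyloxy ketone of one half and the 2-acyloxy-1,3-dione of the other.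

Step 33
Reactants: 47 tetrakis(tert-butyldimethylsilyl) ether of CNP0283591.2 (all four phenols silylated; 5Z,7S,6'R,7'R)
Product: 48 CNP0283591.2 (target)
Conditions: Bu4NF (5 equiv), AcOH (6 equiv), THF, 0 °C
Reagents that add atoms: none
Why: Acetic-acid-buffered fluoride desilylation cleaves aryl silyl ethers within minutes in the cold, conditions under which the allylic acetate, both aryl esters, the tertiary alcohol and the polyene chromophore should survive.

**Compound list**

1 | (2E)-pent-2-en-4-yn-1-ol | OC/C=C/C#C | starting material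
2 | tert-butyldimethyl{[(2E)-pent-2-en-4-yn-1-yl]oxy}silane | CC(C)(C)[Si](C)(C)OC/C=C/C#C | intermediate
3 | ethyl but-2-ynoate | CCOC(=O)C#CC | starting material
4 | ethyl (2E)-2,3-dibromobut-2-enoate | CCOC(=O)/C(Br)=C(\Br)C | intermediate
5 | ethyl (2E,6E)-2-bromo-8-[(tert-butyldimethylsilyl)oxy]-3-methylocta-2,6-dien-4-ynoate | CCOC(=O)/C(Br)=C(\C#C/C=C/CO[Si](C)(C)C(C)(C)C)C | intermediate
6 | (2E,6E)-2-bromo-8-[(tert-butyldimethylsilyl)oxy]-3-methylocta-2,6-dien-4-yn-1-ol | OC/C(Br)=C(\C#C/C=C/CO[Si](C)(C)C(C)(C)C)C | intermediate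
7 | (S)-2-methylglycidol | C[C@]1(CO)CO1 | starting material
8 | (2S)-3-[(4-methoxyphenyl)methoxy]-2-methylpropane-1,2-diol | C[C@](O)(CO)COCc1ccc(OC)cc1 | intermediate
9 | (2R)-2-hydroxy-3-[(4-methoxyphenyl)methoxy]-2-methylpropanoic acid | C[C@](O)(C(=O)O)COCc1ccc(OC)cc1 | intermediate
10 | (2R)-2-hydroxy-N-methoxy-3-[(4-methoxyphenyl)methoxy]-N,2-dimethylpropanamide | C[C@](O)(C(=O)N(C)OC)COCc1ccc(OC)cc1 | intermediate
11 | lithium (2Z,6E)-8-[(tert-butyldimethylsilyl)oxy]-2-lithio-3-methylocta-2,6-dien-4-yn-1-olate | [Li]OC/C([Li])=C(\C#C/C=C/CO[Si](C)(C)C(C)(C)C)C | intermediate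
12 | chloromagnesium alkoxide of 10 | C[C@](O[Mg]Cl)(C(=O)N(C)OC)COCc1ccc(OC)cc1 | intermediate
13 | (2R,4E,8E)-10-[(tert-butyldimethylsilyl)oxy]-2-hydroxy-4-(hydroxymethyl)-1-[(4-methoxyphenyl)methoxy]-2,5-dimethyldeca-4,8-dien-6-yn-3-one | OC/C(C(=O)[C@](C)(O)COCc1ccc(OC)cc1)=C(\C#C/C=C/CO[Si](C)(C)C(C)(C)C)C | intermediate
14 | (2R,4E,8E)-10-[(tert-butyldimethylsilyl)oxy]-1,2-dihydroxy-4-(hydroxymethyl)-2,5-dimethyldeca-4,8-dien-6-yn-3-one | OC/C(C(=O)[C@](C)(O)CO)=C(\C#C/C=C/CO[Si](C)(C)C(C)(C)C)C | intermediate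
15 | (2R,8E)-10-[(tert-butyldimethylsilyl)oxy]-1,2-dihydroxy-4-(hydroxymethyl)-2,5-dimethyl-7-(pyrrolidin-1-yl)deca-4,6,8-trien-3-one (4,6-geometry equilibrating) | OCC(C(=O)[C@](C)(O)CO)=C(C)C=C(N1CCCC1)/C=C/CO[Si](C)(C)C(C)(C)C | intermediate
16 | (2R)-1-{6-[(1E)-3-[(tert-butyldimethylsilyl)oxy]prop-1-en-1-yl]-4-methyl-2H-pyran-3-yl}-2,3-dihydroxy-2-methylpropan-1-one | CC1=C(C(=O)[C@](C)(O)CO)COC(/C=C/CO[Si](C)(C)C(C)(C)C)=C1 | intermediate
17 | (2R)-3-{6-[(1E)-3-[(tert-butyldimethylsilyl)oxy]prop-1-en-1-yl]-4-methyl-2H-pyran-3-yl}-2-hydroxy-2-methyl-3-oxopropanal | CC1=C(C(=O)[C@](C)(O)C=O)COC(/C=C/CO[Si](C)(C)C(C)(C)C)=C1 | intermediate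
18 | bis(bromomagnesium) alkoxide–dienolate of 17 (4-methylidene-4H-pyran form) | C=C1C=C(/C=C/CO[Si](C)(C)C(C)(C)C)OCC1=C(O[Mg]Br)[C@](C)(O[Mg]Br)C=O | intermediate
19 | (6R,7R)-3-[(1E)-3-[(tert-butyldimethylsilyl)oxy]prop-1-en-1-yl]-6,7-dihydroxy-7-methyl-5,6,7,8-tetrahydro-1H-isochromen-8-one | CC(C)(C)[Si](C)(C)OC/C=C/C1=CC2=C(CO1)C(=O)[C@](C)(O)[C@H](O)C2 | intermediate
20 | orsellinic acid (2,4-dihydroxy-6-methylbenzoic acid) | Cc1cc(O)cc(O)c1C(=O)O | starting material
21 | tert-butyldimethylsilyl 2,4-bis[(tert-butyldimethylsilyl)oxy]-6-methylbenzoate | Cc1cc(O[Si](C)(C)C(C)(C)C)cc(O[Si](C)(C)C(C)(C)C)c1C(=O)O[Si](C)(C)C(C)(C)C | intermediate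
22 | 2,4-bis[(tert-butyldimethylsilyl)oxy]-6-methylbenzoyl chloride | Cc1cc(O[Si](C)(C)C(C)(C)C)cc(O[Si](C)(C)C(C)(C)C)c1C(Cl)=O | intermediate
23 | (6R,7R)-3-[(1E)-3-[(tert-butyldimethylsilyl)oxy]prop-1-en-1-yl]-7-hydroxy-7-methyl-8-oxo-5,6,7,8-tetrahydro-1H-isochromen-6-yl 2,4-bis[(tert-butyldimethylsilyl)oxy]-6-methylbenzoate | CC(C)(C)[Si](C)(C)OC/C=C/C1=CC2=C(CO1)C(=O)[C@](C)(O)[C@H](OC(=O)c1c(C)cc(O[Si](C)(C)C(C)(C)C)cc1O[Si](C)(C)C(C)(C)C)C2 | intermediate
24 | (6R,7R)-7-hydroxy-3-[(1E)-3-hydroxyprop-1-en-1-yl]-7-methyl-8-oxo-5,6,7,8-tetrahydro-1H-isochromen-6-yl 2,4-bis[(tert-butyldimethylsilyl)oxy]-6-methylbenzoate | OC/C=C/C1=CC2=C(CO1)C(=O)[C@](C)(O)[C@H](OC(=O)c1c(C)cc(O[Si](C)(C)C(C)(C)C)cc1O[Si](C)(C)C(C)(C)C)C2 | intermediate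
25 | (6R,7R)-7-hydroxy-7-methyl-8-oxo-3-[(1E)-3-oxoprop-1-en-1-yl]-5,6,7,8-tetrahydro-1H-isochromen-6-yl 2,4-bis[(tert-butyldimethylsilyl)oxy]-6-methylbenzoate | O=C/C=C/C1=CC2=C(CO1)C(=O)[C@](C)(O)[C@H](OC(=O)c1c(C)cc(O[Si](C)(C)C(C)(C)C)cc1O[Si](C)(C)C(C)(C)C)C2 | intermediate
26 | triethyl{[(2E)-pent-2-en-4-yn-1-yl]oxy}silane | CC[Si](CC)(CC)OC/C=C/C#C | intermediate
27 | ethyl (2E,6E)-2-bromo-3-methyl-8-[(triethylsilyl)oxy]octa-2,6-dien-4-ynoate | CCOC(=O)/C(Br)=C(\C#C/C=C/CO[Si](CC)(CC)CC)C | intermediate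
28 | (2E,6E)-2-bromo-3-methyl-8-[(triethylsilyl)oxy]octa-2,6-dien-4-yn-1-ol | OC/C(Br)=C(\C#C/C=C/CO[Si](CC)(CC)CC)C | intermediate
29 | (R)-2-methylglycidol | C[C@@]1(CO)CO1 | starting material
30 | (2R)-3-[(4-methoxyphenyl)methoxy]-2-methylpropane-1,2-diol | C[C@@](O)(CO)COCc1ccc(OC)cc1 | intermediate
31 | (2S)-2-hydroxy-3-[(4-methoxyphenyl)methoxy]-2-methylpropanoic acid | C[C@@](O)(C(=O)O)COCc1ccc(OC)cc1 | intermediate
32 | (2S)-2-hydroxy-N-methoxy-3-[(4-methoxyphenyl)methoxy]-N,2-dimethylpropanamide | C[C@@](O)(C(=O)N(C)OC)COCc1ccc(OC)cc1 | intermediate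
33 | lithium (2Z,6E)-2-lithio-3-methyl-8-[(triethylsilyl)oxy]octa-2,6-dien-4-yn-1-olate | [Li]OC/C([Li])=C(\C#C/C=C/CO[Si](CC)(CC)CC)C | intermediate
34 | chloromagnesium alkoxide of 32 | C[C@@](O[Mg]Cl)(C(=O)N(C)OC)COCc1ccc(OC)cc1 | intermediate
35 | (2S,4E,8E)-2-hydroxy-4-(hydroxymethyl)-1-[(4-methoxyphenyl)methoxy]-2,5-dimethyl-10-[(triethylsilyl)oxy]deca-4,8-dien-6-yn-3-one | OC/C(C(=O)[C@@](C)(O)COCc1ccc(OC)cc1)=C(\C#C/C=C/CO[Si](CC)(CC)CC)C | intermediate
36 | (2S,4E,8E)-2,10-dihydroxy-4-(hydroxymethyl)-1-[(4-methoxyphenyl)methoxy]-2,5-dimethyldeca-4,8-dien-6-yn-3-one | OC/C(C(=O)[C@@](C)(O)COCc1ccc(OC)cc1)=C(\C#C/C=C/CO)C | intermediate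
37 | (2S,8E)-2,10-dihydroxy-4-(hydroxymethyl)-1-[(4-methoxyphenyl)methoxy]-2,5-dimethyl-7-(pyrrolidin-1-yl)deca-4,6,8-trien-3-one (4,6-geometry equilibrating) | OCC(C(=O)[C@@](C)(O)COCc1ccc(OC)cc1)=C(C)C=C(N1CCCC1)/C=C/CO | intermediate
38 | (2S)-2-hydroxy-1-{6-[(1E)-3-hydroxyprop-1-en-1-yl]-4-methyl-2H-pyran-3-yl}-3-[(4-methoxyphenyl)methoxy]-2-methylpropan-1-one | CC1=C(C(=O)[C@@](C)(O)COCc2ccc(OC)cc2)COC(/C=C/CO)=C1 | intermediate
39 | (2E)-3-{5-[(2S)-2-hydroxy-3-[(4-methoxyphenyl)methoxy]-2-methylpropanoyl]-4-methyl-6H-pyran-2-yl}prop-2-en-1-yl acetate | CC1=C(C(=O)[C@@](C)(O)COCc2ccc(OC)cc2)COC(/C=C/COC(C)=O)=C1 | intermediate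
40 | lithium alkoxide of 39 | CC1=C(C(=O)[C@@](C)(O[Li])COCc2ccc(OC)cc2)COC(/C=C/COC(C)=O)=C1 | intermediate
41 | (2S)-1-{6-[(1E)-3-(acetyloxy)prop-1-en-1-yl]-4-methyl-2H-pyran-3-yl}-3-[(4-methoxyphenyl)methoxy]-2-methyl-1-oxopropan-2-yl 2,4-bis[(tert-butyldimethylsilyl)oxy]-6-methylbenzoate | CC1=C(C(=O)[C@@](C)(OC(=O)c2c(C)cc(O[Si](C)(C)C(C)(C)C)cc2O[Si](C)(C)C(C)(C)C)COCc2ccc(OC)cc2)COC(/C=C/COC(C)=O)=C1 | intermediate
42 | (2S)-1-{6-[(1E)-3-(acetyloxy)prop-1-en-1-yl]-4-methyl-2H-pyran-3-yl}-3-hydroxy-2-methyl-1-oxopropan-2-yl 2,4-bis[(tert-butyldimethylsilyl)oxy]-6-methylbenzoate | CC1=C(C(=O)[C@@](C)(OC(=O)c2c(C)cc(O[Si](C)(C)C(C)(C)C)cc2O[Si](C)(C)C(C)(C)C)CO)COC(/C=C/COC(C)=O)=C1 | intermediate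
43 | (2S)-1-{6-[(1E)-3-(acetyloxy)prop-1-en-1-yl]-4-methyl-2H-pyran-3-yl}-2-methyl-1,3-dioxopropan-2-yl 2,4-bis[(tert-butyldimethylsilyl)oxy]-6-methylbenzoate | CC1=C(C(=O)[C@@](C)(OC(=O)c2c(C)cc(O[Si](C)(C)C(C)(C)C)cc2O[Si](C)(C)C(C)(C)C)C=O)COC(/C=C/COC(C)=O)=C1 | intermediate
44 | bromomagnesium dienolate of 43 (4-methylidene-4H-pyran form) | C=C1C=C(/C=C/COC(C)=O)OCC1=C(O[Mg]Br)[C@@](C)(OC(=O)c1c(C)cc(O[Si](C)(C)C(C)(C)C)cc1O[Si](C)(C)C(C)(C)C)C=O | intermediate
45 | (7S)-3-[(1E)-3-(acetyloxy)prop-1-en-1-yl]-6-hydroxy-7-methyl-8-oxo-5,6,7,8-tetrahydro-1H-isochromen-7-yl 2,4-bis[(tert-butyldimethylsilyl)oxy]-6-methylbenzoate (both C6 epimers) | CC(=O)OC/C=C/C1=CC2=C(CO1)C(=O)[C@@](C)(OC(=O)c1c(C)cc(O[Si](C)(C)C(C)(C)C)cc1O[Si](C)(C)C(C)(C)C)C(O)C2 | intermediate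
46 | (7S)-3-[(1E)-3-(acetyloxy)prop-1-en-1-yl]-7-methyl-6,8-dioxo-5,6,7,8-tetrahydro-1H-isochromen-7-yl 2,4-bis[(tert-butyldimethylsilyl)oxy]-6-methylbenzoate | CC(=O)OC/C=C/C1=CC2=C(CO1)C(=O)[C@@](C)(OC(=O)c1c(C)cc(O[Si](C)(C)C(C)(C)C)cc1O[Si](C)(C)C(C)(C)C)C(=O)C2 | intermediate
47 | tetrakis(tert-butyldimethylsilyl) ether of CNP0283591.2 (all four phenols silylated; 5Z,7S,6'R,7'R) | CC(=O)OC/C=C/C1=CC2=C(CO1)C(=O)[C@@](C)(OC(=O)c1c(C)cc(O[Si](C)(C)C(C)(C)C)cc1O[Si](C)(C)C(C)(C)C)C(=O)/C2=C\C=C\C1=CC2=C(CO1)C(=O)[C@](C)(O)[C@H](OC(=O)c1c(C)cc(O[Si](C)(C)C(C)(C)C)cc1O[Si](C)(C)C(C)(C)C)C2 | intermediate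
48 | CNP0283591.2: (5Z,7S)-3-[(1E)-3-(acetyloxy)prop-1-en-1-yl]-5-{(2E)-3-[(6R,7R)-6-[(2,4-dihydroxy-6-methylbenzoyl)oxy]-7-hydroxy-7-methyl-8-oxo-5,6,7,8-tetrahydro-1H-isochromen-3-yl]prop-2-en-1-ylidene}-7-methyl-6,8-dioxo-5,6,7,8-tetrahydro-1H-isochromen-7-yl 2,4-dihydroxy-6-methylbenzoate | CC(=O)OC/C=C/C1=CC2=C(CO1)C(=O)[C@@](C)(OC(=O)c1c(C)cc(O)cc1O)C(=O)/C2=C\C=C\C1=CC2=C(CO1)C(=O)[C@](C)(O)[C@H](OC(=O)c1c(C)cc(O)cc1O)C2 | target

**Count and risks**

Total: 33 steps. Longest linear sequence: 13 steps (steps 1, 3, 4, 8, 9, 10, 11, 12, 15, 16, 17, 32, 33; the left-half line through steps 18, 19, 20, 24, 25, 26, 27, 28, 29, 30, 31, 32, 33 is equally long).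

Steps most likely to fail:

1. Step 10 (the same reaction recurs as step 25). What may go wrong: the amine adduct may fail to exchange nitrogen for the tethered oxygen, or the freshly formed monocyclic pyran may drain into its ring-opened oxatriene and oligomerise on concentration. Fallback, from 14 back to 16: the oxygen is brought in by carbon–oxygen cross-coupling instead of an amine relay. Conjugate hydroiodination of the ynenone 14 (NaI, AcOH, MeCN, 20 °C) should give the iodo trienone F1, with iodine on the alkyne terminus and cis to the chain. CuI (10 mol %), 1,10-phenanthroline and Cs2CO3 in toluene at 80 °C should then close the six-membered enol ether by intramolecular O-vinylation and give 16.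

2. Step 12. What may go wrong: deprotonation of the electron-rich pyranyl methyl may be too slow, so that α-ketol rearrangement or deformylation of the α-hydroxy-β-keto aldehyde overtakes ring closure. Fallback, from 13 back to 19: the same C5'–C6' bond is made before the pyran is closed, where the methyl sits on an electron-poor ynenone and is more acidic. Et3SiCl/imidazole should protect the free hydroxymethyl group of 13 to give the mixed bis-silyl ether F2, and DDQ (wet CH2Cl2, 0 °C) should then free the primary alcohol of the diol F3. SO3·pyridine/DMSO should give the α-hydroxy aldehyde F4, and MgBr2·OEt2/i-Pr2NEt should close the carbocycle under the same chelate control to the cyclohexenone diol F5. AcOH/THF/H2O should remove only the triethylsilyl group and give the enynol F6. Ph3PAuNTf2 (2 mol %, CH2Cl2) should then close the pyran on this ring-fused enynol, for which the 6-endo mode is the one known from 2-alkynylbenzyl alcohols, and so return 19.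

3. Step 27. What may go wrong: acylation of the hindered tertiary alkoxide by the 2,6-disubstituted acid chloride may stall, leaving the alkoxide time for acetate transfer or an α-ketol shift. Fallback, from 20 and 39 back to 41: the acyl group is delivered from a tied-back cyclic donor. Orsellinic acid 20 with acetone, (CF3CO)2O and CF3CO2H should give the benzodioxinone F7, and t-BuMe2SiCl/imidazole its silyl ether F8. Alkoxide 40 (from 39 as in step 27) should open F8 at the ring carbonyl with loss of acetone, giving the salicylate-type tertiary ester F9, which has a free ortho phenol. t-BuMe2SiCl/imidazole should silylate that phenol and return 41.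

**Further compounds**

F1 | step 10 | (2R,4E,6Z,8E)-10-[(tert-butyldimethylsilyl)oxy]-1,2-dihydroxy-4-(hydroxymethyl)-7-iodo-2,5-dimethyldeca-4,6,8-trien-3-one | OC/C(C(=O)[C@](C)(O)CO)=C(C)\C=C(/I)\C=C\CO[Si](C)(C)C(C)(C)C
F2 | step 12 | (2R,4E,8E)-10-[(tert-butyldimethylsilyl)oxy]-2-hydroxy-1-[(4-methoxyphenyl)methoxy]-2,5-dimethyl-4-{[(triethylsilyl)oxy]methyl}deca-4,8-dien-6-yn-3-one | CC[Si](CC)(CC)OC/C(C(=O)[C@](C)(O)COCc1ccc(OC)cc1)=C(\C#C/C=C/CO[Si](C)(C)C(C)(C)C)C
F3 | step 12 | (2R,4E,8E)-10-[(tert-butyldimethylsilyl)oxy]-1,2-dihydroxy-2,5-dimethyl-4-{[(triethylsilyl)oxy]methyl}deca-4,8-dien-6-yn-3-one | CC[Si](CC)(CC)OC/C(C(=O)[C@](C)(O)CO)=C(\C#C/C=C/CO[Si](C)(C)C(C)(C)C)C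
F4 | step 12 | (2R,4E,8E)-10-[(tert-butyldimethylsilyl)oxy]-2-hydroxy-2,5-dimethyl-3-oxo-4-{[(triethylsilyl)oxy]methyl}deca-4,8-dien-6-ynal | CC[Si](CC)(CC)OC/C(C(=O)[C@](C)(O)C=O)=C(\C#C/C=C/CO[Si](C)(C)C(C)(C)C)C
F5 | step 12 | (5R,6R)-3-{(3E)-5-[(tert-butyldimethylsilyl)oxy]pent-3-en-1-yn-1-yl}-5,6-dihydroxy-6-methyl-2-{[(triethylsilyl)oxy]methyl}cyclohex-2-en-1-one | CC[Si](CC)(CC)OCC1=C(C#C/C=C/CO[Si](C)(C)C(C)(C)C)C[C@@H](O)[C@@](C)(O)C1=O
F6 | step 12 | (5R,6R)-3-{(3E)-5-[(tert-butyldimethylsilyl)oxy]pent-3-en-1-yn-1-yl}-5,6-dihydroxy-2-(hydroxymethyl)-6-methylcyclohex-2-en-1-one | OCC1=C(C#C/C=C/CO[Si](C)(C)C(C)(C)C)C[C@@H](O)[C@@](C)(O)C1=O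
F7 | step 27 | 7-hydroxy-2,2,5-trimethyl-4H-1,3-benzodioxin-4-one | Cc1cc(O)cc2OC(C)(C)OC(=O)c12
F8 | step 27 | 7-[(tert-butyldimethylsilyl)oxy]-2,2,5-trimethyl-4H-1,3-benzodioxin-4-one | Cc1cc(O[Si](C)(C)C(C)(C)C)cc2OC(C)(C)OC(=O)c12
F9 | step 27 | (2S)-1-{6-[(1E)-3-(acetyloxy)prop-1-en-1-yl]-4-methyl-2H-pyran-3-yl}-3-[(4-methoxyphenyl)methoxy]-2-methyl-1-oxopropan-2-yl 4-[(tert-butyldimethylsilyl)oxy]-2-hydroxy-6-methylbenzoate | CC1=C(C(=O)[C@@](C)(OC(=O)c2c(C)cc(O[Si](C)(C)C(C)(C)C)cc2O)COCc2ccc(OC)cc2)COC(/C=C/COC(C)=O)=C1
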